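**Retrosynthetic overview**
- The only ring to build is the pyridone ring of the 4-quinolone; the benzene ring comes intact from N-methylisatoic anhydride.
- Key disconnection: the C3–C4 bond, formed by an intermolecular Claisen-type C-acylation of the terminal enolate of heptadecan-2-one with the C4 carbonyl of N-methylisatoic anhydride.
- After CO2 loss, the N-methylaniline nitrogen condenses onto the side-chain ketone (N1–C2 bond), which closes the pyridone ring last.
- Heptadecan-2-one comes from palmitoyl chloride by Weinreb amide formation and MeMgBr addition.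

Assumption: the target has no stereocentre and no stereogenic double bond, so the "single enantiomer" requirement is met trivially and nothing stereochemical needs to be set.

**Step 1**
Reactants: 1 hexadecanoyl chloride (palmitoyl chloride)
Product: 2 N-methoxy-N-methylhexadecanamide
Conditions: MeNH(OMe)·HCl (1.1 equiv), Et3N (2.2 equiv), CH2Cl2, 0 °C → rt, 2 h
Reagents that add atoms: N,O-dimethylhydroxylamine hydrochloride, CNOC.Cl
Why: Nucleophilic acyl substitution (Weinreb amide formation) of a reactive acid chloride by the hydroxylamine, with Et3N scavenging HCl; no stereocentre is involved.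

**Step 2**
Reactants: 2 N-methoxy-N-methylhexadecanamide
Product: 4 heptadecan-2-one, via magnesium hemiaminal chelate 3 (not isolated)
Conditions: MeMgBr (1.3 equiv), THF, 0 °C → rt, 1 h; then 1 M HCl, 0 °C
Reagents that add atoms: methylmagnesium bromide, C[Mg]Br
Why: Weinreb ketone synthesis, in which MeMgBr adds once to give the stable five-membered Mg chelate 3 that collapses to the methyl ketone only on acidic quench, so over-addition is blocked; no stereocentre is formed.

**Step 3**
Reactants: 4 heptadecan-2-one (2.0 equiv); 5 N-methylisatoic anhydride (1.0 equiv)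
Product: 9 1-methyl-2-pentadecylquinolin-4(1H)-one, via lithium enolate 6 (not isolated), via lithium carbamate adduct 7 (not isolated), via amino diketone 8 (not isolated)
Conditions: LDA (2.1 equiv, commercial solution), THF, −78 °C, 1 h; then 5 in THF, −78 °C → rt, 16 h; 1 M HCl to pH 6
Reagents that add atoms: none
Why: Intermolecular Claisen-type condensation in which the kinetic terminal enolate 6 opens the anhydride at its more electrophilic C4 carbonyl, the carbamate 7 loses CO2 on protonation, and the freed N-methylaniline nitrogen of 8 cyclodehydrates onto the side-chain ketone to give the 4-quinolone (the second equivalent of enolate acts as base for the acidic 1,3-diketone and is recovered as 4); no stereocentre is formed.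

**Compound list**
1 | hexadecanoyl chloride (palmitoyl chloride) | CCCCCCCCCCCCCCCC(=O)Cl | starting material
2 | N-methoxy-N-methylhexadecanamide | CCCCCCCCCCCCCCCC(=O)N(C)OC | intermediate
3 | bromomagnesium 2-[methoxy(methyl)amino]heptadecan-2-olate (tetrahedral chelate) | CCCCCCCCCCCCCCCC(C)(O[Mg]Br)N(C)OC | intermediate
4 | heptadecan-2-one | CCCCCCCCCCCCCCCC(C)=O | intermediate
5 | N-methylisatoic anhydride (1-methyl-2H-3,1-benzoxazine-2,4(1H)-dione) | CN1C(=O)OC(=O)c2ccccc21 | starting material
6 | lithium heptadec-1-en-2-olate | CCCCCCCCCCCCCCCC(=C)O[Li] | intermediate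
7 | lithium N-methyl-N-[2-(3-oxooctadecanoyl)phenyl]carbamate | CCCCCCCCCCCCCCCC(=O)CC(=O)c1ccccc1N(C)C(=O)O[Li] | intermediate
8 | 1-[2-(methylamino)phenyl]octadecane-1,3-dione | CCCCCCCCCCCCCCCC(=O)CC(=O)c1ccccc1NC | intermediate
9 | 1-methyl-2-pentadecylquinolin-4(1H)-one (1-methyl-2-pentadecyl-4(1H)-quinolone) | CCCCCCCCCCCCCCCc1cc(=O)c2ccccc2n1C | target

**Step count and risk**
Total steps: 3. Longest linear sequence: 3 (1 → 2 → 4 → 9); compound 5 is purchased.

Steps most likely to fail, in order of risk:

Step 3 (enolate scrambling, ketone self-aldol, attack at the carbamate carbonyl or incomplete cyclodehydration can lower the yield). The fallback sets out from 4 and comes back at 9. A crossed Claisen condensation of 4 with methyl 2-fluorobenzoate (NaH, THF, 60 °C) gives 1-(2-fluorophenyl)octadecane-1,3-dione F1. Methylamine (EtOH, rt) condenses at the more reactive aliphatic carbonyl to give (Z)-1-(2-fluorophenyl)-3-(methylamino)octadec-2-en-1-one F2. Heating with K2CO3 in DMF at 130 °C closes the ring by intramolecular SNAr of the enaminone nitrogen on the ortho-acyl-activated aryl fluoride, giving 9.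

Step 2 (sluggish or incomplete Grignard addition to the waxy, poorly soluble long-chain amide). The fallback sets out from 2 and comes back at 4. Reduction of 2 with LiAlH4 (THF, 0 °C) gives hexadecanal F3. MeMgBr addition to this far more electrophilic aldehyde gives racemic heptadecan-2-ol F4, whose stereocentre is irrelevant. Oxidation with Dess–Martin periodinane (CH2Cl2, rt) then gives 4.

Step 1 (partial hydrolysis of the acid chloride or difficult separation of the amide from palmitic acid). The fallback sets out from 1 and comes back at 4, bypassing 2. C-acylation of Meldrum's acid with 1 (pyridine, CH2Cl2, 0 °C) gives 5-(1-hydroxyhexadecylidene)-2,2-dimethyl-1,3-dioxane-4,6-dione F5. Refluxing this in AcOH/H2O hydrolyses the acetonide and doubly decarboxylates to give 4.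

**Further compounds**
F1 | step 3 | 1-(2-fluorophenyl)octadecane-1,3-dione | CCCCCCCCCCCCCCCC(=O)CC(=O)c1ccccc1F
F2 | step 3 | (Z)-1-(2-fluorophenyl)-3-(methylamino)octadec-2-en-1-one | CN/C(CCCCCCCCCCCCCCC)=C\C(=O)c1ccccc1F
F3 | step 2 | hexadecanal | CCCCCCCCCCCCCCCC=O
F4 | step 2 | heptadecan-2-ol (racemic) | CCCCCCCCCCCCCCCC(C)O
F5 | step 1 | 5-(1-hydroxyhexadecylidene)-2,2-dimethyl-1,3-dioxane-4,6-dione | CCCCCCCCCCCCCCCC(O)=C1C(=O)OC(C)(C)OC1=O
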